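1. Target cannot appear at once. Substrate must first become intermediate A, then intermediate B, and only then can it meet reagent, whereas side product leaks from substrate in one step.

| flask | substrate | reagent | remark | time |
|---|---|---|---|---|
| north-west | 0.14 M | 0.0840 M | one stirred flow tank at steady state, fed with the mixture as stated, mean residence time 20 h |  |
| south-east | 0.14 M | 0.0840 M | everything together in a closed stirred flask, run for 20 h | 20 h |
| south | 0.14 M | 0.0840 M (fed, over 16.0 h) | a stirred flask in which reagent is dosed at a steady rate over 16.0 h without added volume, worked up at 20 h | 20 h |
| north | 0.14 M (fed, over 16.0 h) | 0.0840 M | a stirred flask in which substrate is dosed at a steady rate over 16.0 h without added volume, worked up at 20 h | 20 h |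

* the set-up with the highest share of target in all that became target or side product, at the outlet or at the end ("none" if the first two lie within 2 percentage points) (north-west / south-east / south / north / none)
* share of target in all that became target or side product, at the outlet or at the end, north-west
* share of target in all that became target or side product, at the outlet or at the end, south-east
* share of target in all that became target or side product, at the outlet or at the end, south
* share of target in all that became target or side product, at the outlet or at the end, north

- the stated concentrations are those of everything mixed, before any reaction; amounts are the same in each set-up
- the feed brings no volume worth counting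
- run time (south-east): 20 h

    substrate ⇌ intermediate A (K1 = 2.8, k1 = 0.0542 h⁻¹)
    intermediate A → intermediate B (k2 = 0.00892 h⁻¹)
    intermediate B → side product (k3 = 0.00213 h⁻¹)
    reagent + intermediate B → target (k4 = 0.723 L mol⁻¹ h⁻¹)
    substrate → side product (k5 = 9.30 × 10⁻⁴ h⁻¹)
    reagent ⇌ dormant form (K6 = 0.67, k6 = 0.0386 h⁻¹)

2. This reckoning sets reagent at its balance with dormant form, which gives free reagent R = 0.0503 M, and it ignores the loss of substrate.

3. In a young charge, intermediate A grows with time t, and intermediate B with t times the average wait of intermediate A, which is t over 2. Target then grows with a further wait, t over 3, while side product grows with t. Target over side product is therefore the product of the 2 waits over T squared. Here T, the overtaking time, is the root of the leak constant 9.30 × 10⁻⁴ h⁻¹ over the product of 0.0542 h⁻¹, 0.00892 h⁻¹, 0.723 L mol⁻¹ h⁻¹ and R: 7.27 h.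

4. The second time is the effective wait a, the root of the product of the 2 waits, and the share is a²/(a²+T²).
- South-east: the waits are 10.0 h and 6.67 h, so a = 8.16 h, which gives 55.8%.
- South: reagent arrives late, and weighting it by the growth of intermediate B trims a to 7.62 h, which gives 52.4%.
- North: substrate ages are spread, and the mean cube of age over the mean age, in place of the run time squared, gives a = 5.89 h, so the share is 39.6%.
- North-west: intermediate A lives 12.8 h in the tank and intermediate B 11.3 h. These lifetimes are the waits, so a = 12.0 h, and the share is 73.2%.

The longest effective wait picks north-west.

5. The forecast also names north-west, with different numbers: north-west 72% (70% to 74%), south-east 56% (52% to 60%), south 55% (50% to 59%), north 41% (36% to 46%). Its ground: “The tank's residence-time tail gives the B-to-target step the most time”.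

6. The simulation gives north-west: north-west 72.2%, south-east 53.8%, south 53.5%, north 38.2%.

In north at 12.8 h, substrate enters intermediate A 58 times as fast as it leaks to side product (forward rate alone). Even so, at the end of north, with a below T, target stands at 0.517% against 0.838% of side product, while intermediate A holds 38.7%.

The neighbour is north with 0.21 M of reagent. There T shrinks to 4.60 h, and the share reckons to 62.1%. The computed flask gives 55.5%, above the forecast's high end for north.

All constants were chosen freely; what happens was integrated by code.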